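**Plan**

- Retrosynthetic cuts, in order: (1) the acyl–aryl bond C4–C4a of the chromanone, with C4 handed back to O2' as the lactone 21; (2) the C2–C3 bond (arylacetic acid dianion plus aryloxymethyl chloride); (3) the homologation carbon on C1'; (4) the C5'–CMe2 bond (aromatic Claisen rearrangement of the O4' prenyl ether).
- Enabling feature: O2' of ring B is ortho to C1', so C4 can be held as the five-membered aryl lactone O2'–C4(=O)–C3 (a benzofuran-2(3H)-one). This makes C4 a phenyl-ester acyl donor and C3–H acidic (its enol is an aromatic 2-hydroxybenzofuran). C4a of ring A lies para to the 7-OH and ortho to O1 of a resorcinol monoether.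
- Forward order: ring B is elaborated first (O4' prenylation, MOM protection, Claisen, O-methylation, one-carbon homologation). Ring A is joined through C2 by alkylation. Acid removes the MOM groups and closes the lactone. The last step opens the lactone as it closes the pyranone ring.
- Stereochemistry: C3 is the only stereocentre. It is carried racemic and freely epimerising up to 21 and is set in the last step by an acyltransferase-catalysed dynamic kinetic resolution that should convert both enantiomers of 21 into (3S)-22.

Key step: step 12

Assumption: an acyltransferase variant that accepts lactone 21 and forms the (3S)-ketone can be found by screening or engineering; the sense of enantioselection is fixed by the choice of variant and cannot be predicted from the substrate.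

**Route**

Step 1
Reactants: 1 2,3,4-trihydroxybenzaldehyde; 2 prenyl bromide (1-bromo-3-methylbut-2-ene)
Product: 3 2,3-dihydroxy-4-[(3-methylbut-2-en-1-yl)oxy]benzaldehyde
Conditions: 2 (1.05 equiv), NaHCO3, NaI (cat.), DMF, 40 °C, N2
Reagents that add atoms: prenyl bromide CC(C)=CCBr
Why: Williamson etherification under weak-base control, in which the 4-OH (para to the formyl group, the most acidic phenol; the 2-OH is hydrogen-bonded to C=O and the 3-OH is not conjugated) should be the only one ionised and alkylated by the allylic bromide.

Step 2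
Reactants: 3 2,3-dihydroxy-4-[(3-methylbut-2-en-1-yl)oxy]benzaldehyde; 4 chloromethyl methyl ether
Product: 5 2,3-bis(methoxymethoxy)-4-[(3-methylbut-2-en-1-yl)oxy]benzaldehyde
Conditions: NaH (2.2 equiv), 4 (2.5 equiv), DMF, 0 °C → rt
Reagents that add atoms: chloromethyl methyl ether COCCl
Why: Double O-alkylation of the catechol dianion (acetal-type Williamson reaction) masks O2' and O3' with MOM groups that tolerate heat, base and hydride and are removed together by mild acid later.

Step 3
Reactants: 5 2,3-bis(methoxymethoxy)-4-[(3-methylbut-2-en-1-yl)oxy]benzaldehyde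
Product: 6 4-hydroxy-2,3-bis(methoxymethoxy)-5-(2-methylbut-3-en-2-yl)benzaldehyde
Conditions: N,N-diethylaniline, 185 °C (sealed tube or microwave), argon
Reagents that add atoms: none
Why: Aromatic Claisen rearrangement, in which the [3,3] shift delivers the prenyl unit with allylic inversion (as 1,1-dimethylallyl) to C5, the only ortho position that can rearomatise because C3 carries OMOM.

Step 4
Reactants: 6 4-hydroxy-2,3-bis(methoxymethoxy)-5-(2-methylbut-3-en-2-yl)benzaldehyde; 7 iodomethane
Product: 8 4-methoxy-2,3-bis(methoxymethoxy)-5-(2-methylbut-3-en-2-yl)benzaldehyde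
Conditions: K2CO3, 7, DMF, rt → 40 °C
Reagents that add atoms: iodomethane CI
Why: Williamson O-methylation of the phenol (acidified by the para formyl group) fixes the 4'-methoxy group and removes the free hydroxyl ortho to the 1,1-dimethylallyl group that could otherwise cyclise onto the alkene.

Step 5
Reactants: 8 4-methoxy-2,3-bis(methoxymethoxy)-5-(2-methylbut-3-en-2-yl)benzaldehyde; 9 chloroform
Product: 10 rac-2,2,2-trichloro-1-[4-methoxy-2,3-bis(methoxymethoxy)-5-(2-methylbut-3-en-2-yl)phenyl]ethan-1-ol
Conditions: CHCl3 (reagent and solvent), DBU (1.1 equiv), 0 °C → rt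
Reagents that add atoms: chloroform ClC(Cl)Cl
Why: Amidine-promoted addition of trichloromethanide to the non-enolisable aryl aldehyde gives the trichloromethyl carbinol needed for a Jocic-type homologation; the carbinol centre is racemic and is destroyed in the next step.

Step 6
Reactants: 10 rac-2,2,2-trichloro-1-[4-methoxy-2,3-bis(methoxymethoxy)-5-(2-methylbut-3-en-2-yl)phenyl]ethan-1-ol; 11 sodium hydroxide
Product: 12 [4-methoxy-2,3-bis(methoxymethoxy)-5-(2-methylbut-3-en-2-yl)phenyl]acetic acid
Conditions: NaBH4, NaOH, t-BuOH, 55 °C; aqueous citric acid to pH 4 at 0 °C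
Reagents that add atoms: sodium hydroxide [Na+].[OH-]
Why: Reductive Jocic-type one-carbon homologation, in which hydroxide closes the carbinol to a gem-dichloroepoxide, borohydride opens it at the benzylic carbon and the resulting acyl chloride is hydrolysed to the arylacetic acid under basic conditions that MOM ethers and the isolated vinyl group tolerate.

Step 7
Reactants: 13 resorcinol; 4 chloromethyl methyl ether
Product: 14 3-(methoxymethoxy)phenol
Conditions: 13 (3 equiv), NaH (1 equiv), 4 (1 equiv), DMF, 0 °C → rt
Reagents that add atoms: chloromethyl methyl ether COCCl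
Why: Statistical mono-alkylation of the symmetrical diphenol with one equivalent of base and MOMCl in the presence of excess resorcinol should give mainly the mono-MOM ether, which is separable from diol and bis-ether by acidity and polarity.

Step 8
Reactants: 14 3-(methoxymethoxy)phenol; 15 chloromethyl methyl sulfide
Product: 16 1-(methoxymethoxy)-3-[(methylsulfanyl)methoxy]benzene
Conditions: NaH, NaI (cat.), 15, DMF, 0 °C → rt
Reagents that add atoms: chloromethyl methyl sulfide CSCCl
Why: Williamson etherification of the phenoxide installs the methylthiomethyl (O,S-acetal) ether, the standard precursor of an aryl chloromethyl ether.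

Step 9
Reactants: 16 1-(methoxymethoxy)-3-[(methylsulfanyl)methoxy]benzene; 17 sulfuryl chloride
Product: 18 1-(chloromethoxy)-3-(methoxymethoxy)benzene
Conditions: SO2Cl2 (1.05 equiv), CH2Cl2, −78 → 0 °C; volatiles removed, used crude at once
Reagents that add atoms: sulfuryl chloride O=S(=O)(Cl)Cl
Why: Chlorinolysis of the O,S-acetal, in which S-chlorination and loss of methanesulfenyl chloride give an aryloxy-stabilised oxocarbenium ion that chloride captures, should outpace ring chlorination at low temperature.

Step 10
Reactants: 12 [4-methoxy-2,3-bis(methoxymethoxy)-5-(2-methylbut-3-en-2-yl)phenyl]acetic acid; 18 1-(chloromethoxy)-3-(methoxymethoxy)benzene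
Product: 19 rac-2-[4-methoxy-2,3-bis(methoxymethoxy)-5-(2-methylbut-3-en-2-yl)phenyl]-3-[3-(methoxymethoxy)phenoxy]propanoic acid
Conditions: LDA (2.05 equiv), THF, −78 → 0 °C; then 18 (1.1 equiv), −78 °C; aqueous HCl to pH 4 at 0 °C
Reagents that add atoms: 1-(chloromethoxy)-3-(methoxymethoxy)benzene COCOc1cccc(OCCl)c1
Why: C-alkylation of the arylacetic acid enediolate (dianion) with the highly reactive chloromethyl ether forms the C3–C2 bond irreversibly at low temperature, avoiding the base-reversible oxa-Michael chemistry of β-aryloxy esters; C3 is deliberately formed racemic.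

Step 11
Reactants: 19 rac-2-[4-methoxy-2,3-bis(methoxymethoxy)-5-(2-methylbut-3-en-2-yl)phenyl]-3-[3-(methoxymethoxy)phenoxy]propanoic acid
Product: 21 rac-7-hydroxy-3-[(3-hydroxyphenoxy)methyl]-6-methoxy-5-(2-methylbut-3-en-2-yl)-1-benzofuran-2(3H)-one, via triol methyl ester 20 (not isolated)
Conditions: HCl (1.25 M in MeOH), 45 °C; evaporate; then TsOH·H2O (10 mol%), ClCH2CH2Cl, 5 Å molecular sieves, 70 °C
Reagents that add atoms: none
Why: Acid-catalysed acetal exchange in methanol removes the three MOM groups as dimethoxymethane (with Fischer esterification of the acid by the solvent in passing), and acid-catalysed intramolecular transesterification by the 2'-OH then closes the five-membered aryl lactone once methanol is taken up by the sieves; C3 stays racemic.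

Step 12
Reactants: 21 rac-7-hydroxy-3-[(3-hydroxyphenoxy)methyl]-6-methoxy-5-(2-methylbut-3-en-2-yl)-1-benzofuran-2(3H)-one
Product: 22 (3S)-3-[2,3-dihydroxy-4-methoxy-5-(2-methylbut-3-en-2-yl)phenyl]-7-hydroxy-2,3-dihydro-4H-1-benzopyran-4-one
Conditions: acyltransferase (cofactor-free Friedel–Crafts C-acyltransferase of the acetylphloroglucinol PhlACB type from Pseudomonas protegens, variant chosen by screening), potassium phosphate buffer 50 mM, pH 6.8, DMSO 10% v/v, sodium ascorbate, argon, 28 °C; extraction into EtOAc at pH 6
Reagents that add atoms: none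
Why: Proposed new method: the active-site cysteine is expected to open the aryl lactone of (3S)-21 (an internal phenyl ester, the donor type this enzyme class already uses) to an enzyme-bound thioester while releasing the 2'-phenol, after which ring A, activated through its 7-OH, attacks the thioester carbonyl with C4a and rearomatises; this is the mechanism of the known acyltransferase-catalysed Friedel–Crafts acylation and Fries-type acyl shift of resorcinols with phenyl ester donors, and what is new is the intramolecular course, the α-branched lactone donor and the resorcinol monoether acceptor. The chroman-4-one ring closes by 6-exo-trig attack of C4a on the acyl carbon as the five-membered lactone opens, so the step is a net isomerisation without by-product. C3 is controlled by the enzyme active site: the enantiomers of 21 should interconvert at this pH through the aromatic 2-hydroxybenzofuran enol, whereas C3–H of the product aryl ketone is less acidic by an estimated two to three pK units, so all material should be funnelled through the faster-reacting (3S)-lactone (dynamic kinetic resolution), and the product is extracted promptly to keep its configuration. The step needs regioselectivity for C4a over the other ortho carbon (C8 of 22), secured by the para relationship of C4a to the free 7-OH and by the crowding of C8 between two oxygens, and chemoselectivity for C-acylation over hydrolysis, secured by the sequestered acyl-enzyme and the six-membered-ring proximity of C4a.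

**Compound list**

1 | 2,3,4-trihydroxybenzaldehyde | O=Cc1ccc(O)c(O)c1O | starting material
2 | prenyl bromide (1-bromo-3-methylbut-2-ene) | CC(C)=CCBr | starting material
3 | 2,3-dihydroxy-4-[(3-methylbut-2-en-1-yl)oxy]benzaldehyde | O=Cc1ccc(OCC=C(C)C)c(O)c1O | intermediate
4 | chloromethyl methyl ether | COCCl | starting material
5 | 2,3-bis(methoxymethoxy)-4-[(3-methylbut-2-en-1-yl)oxy]benzaldehyde | O=Cc1ccc(OCC=C(C)C)c(OCOC)c1OCOC | intermediate
6 | 4-hydroxy-2,3-bis(methoxymethoxy)-5-(2-methylbut-3-en-2-yl)benzaldehyde | O=Cc1cc(C(C)(C)C=C)c(O)c(OCOC)c1OCOC | intermediate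
7 | iodomethane | CI | starting material
8 | 4-methoxy-2,3-bis(methoxymethoxy)-5-(2-methylbut-3-en-2-yl)benzaldehyde | O=Cc1cc(C(C)(C)C=C)c(OC)c(OCOC)c1OCOC | intermediate
9 | chloroform | ClC(Cl)Cl | starting material
10 | rac-2,2,2-trichloro-1-[4-methoxy-2,3-bis(methoxymethoxy)-5-(2-methylbut-3-en-2-yl)phenyl]ethan-1-ol | OC(c1cc(C(C)(C)C=C)c(OC)c(OCOC)c1OCOC)C(Cl)(Cl)Cl | intermediate
11 | sodium hydroxide | [Na+].[OH-] | starting material
12 | [4-methoxy-2,3-bis(methoxymethoxy)-5-(2-methylbut-3-en-2-yl)phenyl]acetic acid | OC(=O)Cc1cc(C(C)(C)C=C)c(OC)c(OCOC)c1OCOC | intermediate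
13 | resorcinol | Oc1cccc(O)c1 | starting material
14 | 3-(methoxymethoxy)phenol | COCOc1cccc(O)c1 | intermediate
15 | chloromethyl methyl sulfide | CSCCl | starting material
16 | 1-(methoxymethoxy)-3-[(methylsulfanyl)methoxy]benzene | COCOc1cccc(OCSC)c1 | intermediate
17 | sulfuryl chloride | O=S(=O)(Cl)Cl | starting material
18 | 1-(chloromethoxy)-3-(methoxymethoxy)benzene | COCOc1cccc(OCCl)c1 | intermediate
19 | rac-2-[4-methoxy-2,3-bis(methoxymethoxy)-5-(2-methylbut-3-en-2-yl)phenyl]-3-[3-(methoxymethoxy)phenoxy]propanoic acid | OC(=O)C(COc1cccc(OCOC)c1)c1cc(C(C)(C)C=C)c(OC)c(OCOC)c1OCOC | intermediate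
20 | rac-methyl 2-[2,3-dihydroxy-4-methoxy-5-(2-methylbut-3-en-2-yl)phenyl]-3-(3-hydroxyphenoxy)propanoate (triol methyl ester, not isolated) | COC(=O)C(COc1cccc(O)c1)c1cc(C(C)(C)C=C)c(OC)c(O)c1O | intermediate
21 | rac-7-hydroxy-3-[(3-hydroxyphenoxy)methyl]-6-methoxy-5-(2-methylbut-3-en-2-yl)-1-benzofuran-2(3H)-one | O=C1Oc2c(O)c(OC)c(C(C)(C)C=C)cc2C1COc1cccc(O)c1 | intermediate
22 | (3S)-3-[2,3-dihydroxy-4-methoxy-5-(2-methylbut-3-en-2-yl)phenyl]-7-hydroxy-2,3-dihydro-4H-1-benzopyran-4-one | C=CC(C)(C)c1cc([C@H]2COc3cc(O)ccc3C2=O)c(O)c(O)c1OC | target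

**Step count and risks**

Total steps: 12. Longest linear sequence: 9 (steps 1–6, 10, 11, 12); steps 7–9 form the ring A branch.

Most likely to fail:

1. Step 12 (the proposed new method). The enzyme may not turn over the bulky α-branched lactone donor or the monoether acceptor. Other possible failures are background hydrolysis of the lactone, retro-oxa-Michael loss of ring A from the enol of 21, and slow loss of configuration of the product at C3 in the buffer.
Fallback, from 21 back to 22: the lactone is isomerised without enzyme by a Lewis-acid Fries-type transacylation (BF3·OEt2, 1,4-dioxane, 50 °C), in which the activated ring A is acylated by the aryl ester. This gives racemic 3-[2,3-dihydroxy-4-methoxy-5-(2-methylbut-3-en-2-yl)phenyl]-7-hydroxy-2,3-dihydro-4H-1-benzopyran-4-one F1. The racemate is resolved by preparative chromatography on a polysaccharide carbamate chiral stationary phase to give 22 and its (3R)-enantiomer F2. The (3R)-enantiomer F2 is returned to F1 by enolisation at C3 (Et3N, MeOH, rt) and resolved again.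

2. Step 3. The para formyl group may favour loss of the prenyl group (cleavage to the phenol and isoprene) over the [3,3] shift, and the ortho-(1,1-dimethylallyl)phenol may react further at the reaction temperature.
Fallback, from 1 back to 8: 1 is methylated selectively at the 4-OH (iodomethane, Li2CO3, DMF) to 2,3-dihydroxy-4-methoxybenzaldehyde F3. Bromination (NBS, MeCN, 0 °C) at C5, which is para to the 2-OH and meta to the formyl group, should give 5-bromo-2,3-dihydroxy-4-methoxybenzaldehyde F4. Protection (NaH, chloromethyl methyl ether, DMF) gives 5-bromo-4-methoxy-2,3-bis(methoxymethoxy)benzaldehyde F5. A ligand-controlled γ-selective Suzuki–Miyaura coupling of F5 with 3-methylbut-2-en-1-ylboronic acid pinacol ester (Pd(OAc)2, bulky dialkylbiarylphosphine, K3PO4, THF–H2O, 40 °C) should attach the 1,1-dimethylallyl group at C5 and give 8.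

3. Step 6. The gem-dichloroepoxide may ionise at the electron-rich benzylic carbon and be captured by hydroxide or tert-butoxide instead of hydride, giving α-oxygenated acids.
Fallback, from 8 back to 12: Wittig reaction of 8 with (methoxymethyl)triphenylphosphonium chloride and KOtBu (THF, 0 °C) gives 4-methoxy-1-(2-methoxyethenyl)-2,3-bis(methoxymethoxy)-5-(2-methylbut-3-en-2-yl)benzene F6 as an E/Z mixture. Brief hydrolysis of the enol ether (dilute aqueous HCl, THF, 0 °C; aryl MOM ethers should survive) gives [4-methoxy-2,3-bis(methoxymethoxy)-5-(2-methylbut-3-en-2-yl)phenyl]acetaldehyde F7. Pinnick oxidation (NaClO2, NaH2PO4, 2-methylbut-2-ene, t-BuOH–H2O) gives 12.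

**Further compounds**

F1 | step 12 | rac-3-[2,3-dihydroxy-4-methoxy-5-(2-methylbut-3-en-2-yl)phenyl]-7-hydroxy-2,3-dihydro-4H-1-benzopyran-4-one | C=CC(C)(C)c1cc(C2COc3cc(O)ccc3C2=O)c(O)c(O)c1OC
F2 | step 12 | (3R)-3-[2,3-dihydroxy-4-methoxy-5-(2-methylbut-3-en-2-yl)phenyl]-7-hydroxy-2,3-dihydro-4H-1-benzopyran-4-one | C=CC(C)(C)c1cc([C@@H]2COc3cc(O)ccc3C2=O)c(O)c(O)c1OC
F3 | step 3 | 2,3-dihydroxy-4-methoxybenzaldehyde | COc1ccc(C=O)c(O)c1O
F4 | step 3 | 5-bromo-2,3-dihydroxy-4-methoxybenzaldehyde | COc1c(Br)cc(C=O)c(O)c1O
F5 | step 3 | 5-bromo-4-methoxy-2,3-bis(methoxymethoxy)benzaldehyde | COc1c(Br)cc(C=O)c(OCOC)c1OCOC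
F6 | step 6 | 4-methoxy-1-(2-methoxyethenyl)-2,3-bis(methoxymethoxy)-5-(2-methylbut-3-en-2-yl)benzene (E/Z mixture) | COC=Cc1cc(C(C)(C)C=C)c(OC)c(OCOC)c1OCOC
F7 | step 6 | [4-methoxy-2,3-bis(methoxymethoxy)-5-(2-methylbut-3-en-2-yl)phenyl]acetaldehyde | O=CCc1cc(C(C)(C)C=C)c(OC)c(OCOC)c1OCOC
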